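**Retrosynthetic overview**
- The side-chain C–C bond (CH2–CHOH) is cut first: a 2-substituted allylboronate carrying the halogenated ring adds to 3-methylbut-2-enal in a catalytic asymmetric carbonyl allylation.
- The allylboronate goes back through allyl chloride, isopropenyl and methyl ketone to a small ethynyl group on C1.
- The trans Br/Cl pair comes from a chlorohydrin (tertiary OH → Br with chlorine participation), itself from chloride opening at C3 of an epoxide placed by OH-directed epoxidation.
- The only ring is formed first, by a catalytic enantioselective Diels–Alder reaction of isoprene with 2-bromoacrolein; Br is then exchanged for OH with inversion and CHO becomes C≡CH.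

Assumptions: ring positions carry the target's numbering throughout (C1 carbinol carbon, C3 CHCl, C4 CBr(CH3)), and the sense of induction of the two chiral catalysts is taken from their accepted models (if either proves opposite, the other catalyst enantiomer is used). The route is designed from known reaction types and has not been run.

**Step 1**
Reactants: 1 acrolein
Product: 3 2-bromoacrolein, via 2,3-dibromopropanal 2 (not isolated)
Conditions: Br2, DCM, −78 → 0 °C; then Et3N, 0 °C
Reagents that add atoms: bromine, BrBr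
Why: Bromination of the enal C=C followed by E1cB dehydrobromination removes the acidic α-hydrogen and leaves bromine on the α-carbon, with no stereocentre formed.

**Step 2**
Reactants: 3 2-bromoacrolein; 4 isoprene
Product: 5 (1S)-1-bromo-4-methylcyclohex-3-ene-1-carbaldehyde
Conditions: (4R)-2-butyl-4-(1H-indol-3-ylmethyl)-3-tosyl-1,3,2-oxazaborolidin-5-one (10 mol %), DCM, −78 °C
Reagents that add atoms: none
Why: Catalytic enantioselective Diels–Alder reaction in which the boron-bound s-cis bromoacrolein is shielded on one face by the indole ring, so isoprene adds to the open face with "para" regiochemistry and the (R)-tryptophan-derived catalyst sets C1 as S.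

**Step 3**
Reactants: 5 (1S)-1-bromo-4-methylcyclohex-3-ene-1-carbaldehyde
Product: 7 (1R)-1-hydroxy-4-methylcyclohex-3-ene-1-carbaldehyde, via spiro epoxy ether 6 (not isolated)
Conditions: NaOMe, MeOH, −20 → 0 °C; then 1 M aq. HCl–THF, 0 °C (product used crude)
Reagents that add atoms: water, O
Why: Epoxy-ether formation (methoxide adds to the aldehyde and the alkoxide displaces the tertiary bromide in an intramolecular SN2 that inverts C1) is followed by acid hydrolysis at the acetal carbon, which leaves the new C1–O bond and its R configuration untouched.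

**Step 4**
Reactants: 7 (1R)-1-hydroxy-4-methylcyclohex-3-ene-1-carbaldehyde
Product: 8 (1R)-1-ethynyl-4-methylcyclohex-3-en-1-ol
Conditions: dimethyl (1-diazo-2-oxopropyl)phosphonate, K2CO3, MeOH, 0 °C → rt
Reagents that add atoms: dimethyl (1-diazo-2-oxopropyl)phosphonate, CC(=O)C(=[N+]=[N-])P(=O)(OC)OC
Why: Ohira–Bestmann (Seyferth–Gilbert) homologation turns the aldehyde into the terminal alkyne under mild carbonate conditions that tolerate the free tertiary hydroxyl, and C1 is not involved.

**Step 5**
Reactants: 8 (1R)-1-ethynyl-4-methylcyclohex-3-en-1-ol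
Product: 9 (1R,3R,6S)-3-ethynyl-6-methyl-7-oxabicyclo[4.1.0]heptan-3-ol (epoxide cis to the hydroxyl)
Conditions: t-BuOOH (decane), VO(acac)2 (2 mol %), toluene, 0 °C → rt
Reagents that add atoms: tert-butyl hydroperoxide, CC(C)(C)OO
Why: Hydroxyl-directed vanadium-catalysed epoxidation delivers oxygen from the bound tertiary homoallylic alkoxide to the ring alkene on its own face, giving the epoxide cis to the C1 oxygen (ring C3 R, C4 S) while the alkyne is inert.

**Step 6**
Reactants: 9 (1R,3R,6S)-3-ethynyl-6-methyl-7-oxabicyclo[4.1.0]heptan-3-ol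
Product: 10 tert-butyl{[(1R,3R,6S)-3-ethynyl-6-methyl-7-oxabicyclo[4.1.0]heptan-3-yl]oxy}dimethylsilane
Conditions: TBSOTf, 2,6-lutidine, DCM, −78 °C
Reagents that add atoms: tert-butyldimethylsilyl trifluoromethanesulfonate, CC(C)(C)[Si](C)(C)OS(=O)(=O)C(F)(F)F
Why: Silyl triflate O-silylation of the tertiary alcohol is fast at −78 °C (too cold for Lewis-acid epoxide opening), removes the hydrogen-bond donor and makes the C1 oxygen substituent the larger group so that the slim ethynyl group goes axial in the next step.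

**Step 7**
Reactants: 10 tert-butyl{[(1R,3R,6S)-3-ethynyl-6-methyl-7-oxabicyclo[4.1.0]heptan-3-yl]oxy}dimethylsilane
Product: 11 (1S,2S,4R)-4-{[tert-butyl(dimethyl)silyl]oxy}-2-chloro-4-ethynyl-1-methylcyclohexan-1-ol
Conditions: LiCl, AcOH, THF, rt
Reagents that add atoms: lithium chloride, [Li+].[Cl-]
Why: Fürst–Plattner (trans-diaxial) SN2 epoxide opening: in the half-chair with the silyloxy group equatorial and ethynyl axial, chloride attacks the less substituted C3 axially and anti to the epoxide oxygen, which inverts C3 to S and leaves the C4–O bond (S) untouched.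

**Step 8**
Reactants: 11 (1S,2S,4R)-4-{[tert-butyl(dimethyl)silyl]oxy}-2-chloro-4-ethynyl-1-methylcyclohexan-1-ol
Product: 12 tert-butyl{[(1R,3S,4S)-4-bromo-3-chloro-1-ethynyl-4-methylcyclohexyl]oxy}dimethylsilane
Conditions: Me3SiBr, DCM, −40 → −10 °C
Reagents that add atoms: bromotrimethylsilane, C[Si](C)(C)Br
Why: SN1 substitution of the tertiary alcohol with neighbouring-group participation: the anti-periplanar axial chlorine bridges the developing cation on the lower face, so bromide enters the tertiary carbon from the opposite face (net retention, C4 S, Br trans to Cl), as in anti opening of a chloronium ion, while the electron-poor propargylic silyl ether does not ionise at this temperature.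

**Step 9**
Reactants: 12 tert-butyl{[(1R,3S,4S)-4-bromo-3-chloro-1-ethynyl-4-methylcyclohexyl]oxy}dimethylsilane
Product: 13 1-[(1R,3S,4S)-4-bromo-1-{[tert-butyl(dimethyl)silyl]oxy}-3-chloro-4-methylcyclohexyl]ethan-1-one
Conditions: Ph3PAuNTf2 (3 mol %), H2O, 1,4-dioxane, 50 °C
Reagents that add atoms: water, O
Why: Gold-catalysed Markovnikov hydration of the terminal alkyne with a silver-free catalyst that does not abstract the alkyl halides gives the methyl ketone without touching any stereocentre.

**Step 10**
Reactants: 13 1-[(1R,3S,4S)-4-bromo-1-{[tert-butyl(dimethyl)silyl]oxy}-3-chloro-4-methylcyclohexyl]ethan-1-one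
Product: 14 {[(1R,3S,4S)-4-bromo-3-chloro-4-methyl-1-(prop-1-en-2-yl)cyclohexyl]oxy}(tert-butyl)dimethylsilane
Conditions: Cp2Ti(μ-Cl)(μ-CH2)AlMe2 (Tebbe reagent), pyridine (cat.), THF–toluene, −40 → 0 °C
Reagents that add atoms: Tebbe reagent, C[Al-]1(C)C[Ti]([Cl+]1)(C1C=CC=C1)C1C=CC=C1
Why: Tebbe methylenation is a non-basic titanium-carbene olefination that works on hindered α-oxygenated ketones and avoids the E2 loss of HBr that a Wittig ylide would risk, and no stereocentre is affected.

**Step 11**
Reactants: 14 {[(1R,3S,4S)-4-bromo-3-chloro-4-methyl-1-(prop-1-en-2-yl)cyclohexyl]oxy}(tert-butyl)dimethylsilane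
Product: 15 {[(1R,3S,4S)-4-bromo-3-chloro-1-(3-chloroprop-1-en-2-yl)-4-methylcyclohexyl]oxy}(tert-butyl)dimethylsilane
Conditions: NCS, PhSeCl (10 mol %), DCM, rt
Reagents that add atoms: N-chlorosuccinimide, O=C1CCC(=O)N1Cl
Why: Selenium-catalysed ene-type allylic chlorination acts on the only alkene, whose methyl group carries the only allylic hydrogens, and gives the 2-substituted allyl chloride with transposition of the double bond.

**Step 12**
Reactants: 15 {[(1R,3S,4S)-4-bromo-3-chloro-1-(3-chloroprop-1-en-2-yl)-4-methylcyclohexyl]oxy}(tert-butyl)dimethylsilane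
Product: 16 2-{2-[(1R,3S,4S)-4-bromo-1-{[tert-butyl(dimethyl)silyl]oxy}-3-chloro-4-methylcyclohexyl]prop-2-en-1-yl}-4,4,5,5-tetramethyl-1,3,2-dioxaborolane
Conditions: B2pin2, Pd2(dba)3 (2.5 mol %), THF, 60 °C
Reagents that add atoms: bis(pinacolato)diboron, CC1(C)OB(OC1(C)C)B1OC(C)(C)C(C)(C)O1
Why: Palladium-catalysed allylic borylation in which zerovalent palladium ionises only the primary allylic chloride to a π-allyl complex that is borylated at the unhindered CH2 terminus, the unactivated tertiary bromide and secondary chloride being inert to the ligand-free catalyst.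

**Step 13**
Reactants: 16 the allylboronate of step 12; 17 3-methylbut-2-enal
Product: 19 (4S)-2-[(1R,3S,4S)-4-bromo-1-{[tert-butyl(dimethyl)silyl]oxy}-3-chloro-4-methylcyclohexyl]-6-methylhepta-1,5-dien-4-ol, via pinacol borate ester 18 (not isolated)
Conditions: (S)-3,3′-bis(2,4,6-triisopropylphenyl)-1,1′-binaphthyl-2,2′-diyl hydrogen phosphate (10 mol %), 4 Å MS, toluene, −30 °C; aq. NaHCO3 work-up
Reagents that add atoms: none
Why: Chiral phosphoric acid-catalysed carbonyl allylboration through a closed chair (Zimmerman–Traxler) transition state, in which the (S) catalyst directs the allyl group to the Si face of the enal (1,2-addition only) and sets the carbinol as S under reagent control, remote from the ring stereocentres.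

**Step 14**
Reactants: 19 the silyl ether of step 13
Product: 20 (1R,3S,4S)-4-bromo-3-chloro-1-[(4S)-4-hydroxy-6-methylhepta-1,5-dien-2-yl]-4-methylcyclohexan-1-ol
Conditions: HF·pyridine, pyridine, THF, 0 °C → rt
Reagents that add atoms: none
Why: Fluoride-mediated desilylation with buffered HF·pyridine cleaves the tertiary silyl ether without base-induced E2 of the tertiary bromide or acid ionisation of the allylic alcohols, and no stereocentre is touched.

**Compound list**
1 | acrolein (prop-2-enal) | C=CC=O | starting material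
2 | 2,3-dibromopropanal (racemic, not isolated) | O=CC(Br)CBr | intermediate
3 | 2-bromoacrolein (2-bromoprop-2-enal) | C=C(Br)C=O | intermediate
4 | isoprene (2-methylbuta-1,3-diene) | C=CC(C)=C | starting material
5 | (1S)-1-bromo-4-methylcyclohex-3-ene-1-carbaldehyde | O=C[C@]1(Br)CCC(C)=CC1 | intermediate
6 | (3R)-2-methoxy-6-methyl-1-oxaspiro[2.5]oct-5-ene (spiro epoxy ether, both C2 epimers, not isolated) | COC2[C@@]1(O2)CCC(C)=CC1 | intermediate
7 | (1R)-1-hydroxy-4-methylcyclohex-3-ene-1-carbaldehyde | O=C[C@@]1(O)CCC(C)=CC1 | intermediate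
8 | (1R)-1-ethynyl-4-methylcyclohex-3-en-1-ol | C#C[C@@]1(O)CCC(C)=CC1 | intermediate
9 | (1R,3R,6S)-3-ethynyl-6-methyl-7-oxabicyclo[4.1.0]heptan-3-ol (epoxide cis to OH) | C#C[C@@]1(O)CC[C@]2(C)O[C@@H]2C1 | intermediate
10 | tert-butyl{[(1R,3R,6S)-3-ethynyl-6-methyl-7-oxabicyclo[4.1.0]heptan-3-yl]oxy}dimethylsilane | C#C[C@@]1(O[Si](C)(C)C(C)(C)C)CC[C@]2(C)O[C@@H]2C1 | intermediate
11 | (1S,2S,4R)-4-{[tert-butyl(dimethyl)silyl]oxy}-2-chloro-4-ethynyl-1-methylcyclohexan-1-ol (Cl trans to the tertiary OH) | C#C[C@@]1(O[Si](C)(C)C(C)(C)C)CC[C@](C)(O)[C@@H](Cl)C1 | intermediate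
12 | tert-butyl{[(1R,3S,4S)-4-bromo-3-chloro-1-ethynyl-4-methylcyclohexyl]oxy}dimethylsilane | C#C[C@@]1(O[Si](C)(C)C(C)(C)C)CC[C@](C)(Br)[C@@H](Cl)C1 | intermediate
13 | 1-[(1R,3S,4S)-4-bromo-1-{[tert-butyl(dimethyl)silyl]oxy}-3-chloro-4-methylcyclohexyl]ethan-1-one | CC(=O)[C@@]1(O[Si](C)(C)C(C)(C)C)CC[C@](C)(Br)[C@@H](Cl)C1 | intermediate
14 | {[(1R,3S,4S)-4-bromo-3-chloro-4-methyl-1-(prop-1-en-2-yl)cyclohexyl]oxy}(tert-butyl)dimethylsilane | C=C(C)[C@@]1(O[Si](C)(C)C(C)(C)C)CC[C@](C)(Br)[C@@H](Cl)C1 | intermediate
15 | {[(1R,3S,4S)-4-bromo-3-chloro-1-(3-chloroprop-1-en-2-yl)-4-methylcyclohexyl]oxy}(tert-butyl)dimethylsilane | C=C(CCl)[C@@]1(O[Si](C)(C)C(C)(C)C)CC[C@](C)(Br)[C@@H](Cl)C1 | intermediate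
16 | 2-{2-[(1R,3S,4S)-4-bromo-1-{[tert-butyl(dimethyl)silyl]oxy}-3-chloro-4-methylcyclohexyl]prop-2-en-1-yl}-4,4,5,5-tetramethyl-1,3,2-dioxaborolane | C=C(CB2OC(C)(C)C(C)(C)O2)[C@@]1(O[Si](C)(C)C(C)(C)C)CC[C@](C)(Br)[C@@H](Cl)C1 | intermediate
17 | 3-methylbut-2-enal | CC(C)=CC=O | starting material
18 | pinacol borate ester of 19 (O–Bpin on the (4S) carbinol oxygen, not isolated) | C=C(C[C@H](OB2OC(C)(C)C(C)(C)O2)C=C(C)C)[C@@]1(O[Si](C)(C)C(C)(C)C)CC[C@](C)(Br)[C@@H](Cl)C1 | intermediate
19 | (4S)-2-[(1R,3S,4S)-4-bromo-1-{[tert-butyl(dimethyl)silyl]oxy}-3-chloro-4-methylcyclohexyl]-6-methylhepta-1,5-dien-4-ol | C=C(C[C@H](O)C=C(C)C)[C@@]1(O[Si](C)(C)C(C)(C)C)CC[C@](C)(Br)[C@@H](Cl)C1 | intermediate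
20 | (1R,3S,4S)-4-bromo-3-chloro-1-[(4S)-4-hydroxy-6-methylhepta-1,5-dien-2-yl]-4-methylcyclohexan-1-ol | C=C(C[C@H](O)C=C(C)C)[C@@]1(O)CC[C@](C)(Br)[C@@H](Cl)C1 | target

**Step count and risks**
Total steps: 14. Longest linear sequence: 14 steps (acrolein 1 → 20); isoprene 4 and 3-methylbut-2-enal 17 each enter in one step.

The three steps most likely to fail:

Step 8 (tertiary OH → Br) is the most likely to fail. The cation can lose a proton, bromide can enter cis to chlorine if bridging is weak, and HBr can attack the silyl ether. The fallback sets out from 11: anti E2 dehydration with POCl3/pyridine (the C3 hydrogen is syn to the leaving group and cannot be lost) gives tert-butyl{[(1R,5S)-5-chloro-1-ethynyl-4-methylcyclohex-3-en-1-yl]oxy}dimethylsilane F2. Anhydrous HBr is then added in DCM at −78 °C, so that Markovnikov protonation at C5 regenerates the β-chloro cation under kinetic conditions and bromide adds anti to chlorine. The route is rejoined at 12.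

Step 7 (chloride opening of epoxide 10) is the second risk: chloride may attack the tertiary carbon C4 if the wrong half-chair reacts. The fallback sets out from 8 and bypasses the epoxide. Silylation of 8 (TBSOTf, 2,6-lutidine) gives tert-butyl{[(1R)-1-ethynyl-4-methylcyclohex-3-en-1-yl]oxy}dimethylsilane F1. N-chlorosuccinimide in aqueous acetone then forms a chloronium ion that water opens at C4 (Markovnikov, anti, trans-diaxial in the silyloxy-equatorial half-chair). After chromatographic removal of the facial isomer the route is rejoined at 11.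

Step 13 (allylboration) is the third risk: the bulky 2-substituent on the boronate may slow the reaction or erode selectivity. The fallback sets out from 13 and replaces allylation by an aldol reaction. Enolisation with Ipc2BCl/Et3N (the Ipc2BCl enantiomer that sets the carbinol as S) and addition of 17 gives (3S)-1-[(1R,3S,4S)-4-bromo-1-{[tert-butyl(dimethyl)silyl]oxy}-3-chloro-4-methylcyclohexyl]-3-hydroxy-5-methylhex-4-en-1-one F3. Methylenation of the ketone with excess Tebbe reagent (the free hydroxyl is carried as its titanium alkoxide) then gives 19, so 14, 15 and 16 are not needed.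

**Further compounds**
F1 | step 7 | tert-butyl{[(1R)-1-ethynyl-4-methylcyclohex-3-en-1-yl]oxy}dimethylsilane | C#C[C@@]1(O[Si](C)(C)C(C)(C)C)CCC(C)=CC1
F2 | step 8 | tert-butyl{[(1R,5S)-5-chloro-1-ethynyl-4-methylcyclohex-3-en-1-yl]oxy}dimethylsilane | C#C[C@@]1(O[Si](C)(C)C(C)(C)C)CC=C(C)[C@@H](Cl)C1
F3 | step 13 | (3S)-1-[(1R,3S,4S)-4-bromo-1-{[tert-butyl(dimethyl)silyl]oxy}-3-chloro-4-methylcyclohexyl]-3-hydroxy-5-methylhex-4-en-1-one | O=C(C[C@H](O)C=C(C)C)[C@@]1(O[Si](C)(C)C(C)(C)C)CC[C@](C)(Br)[C@@H](Cl)C1
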